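I watched the solid.

| flask | solid substrate | partner | second reagent | remark | time |
|---|---|---|---|---|---|
| south | 13 mM | 1.1 equiv | 4 equiv | run made earlier |  |
| north-west | 69 mM | 1.1 equiv | 4 equiv | run made earlier |  |
| autumn | 80 mM | 1.10 equiv | 4.00 equiv |  | 6.0 min |
| dusk | 20 mM | 1.10 equiv | 4.00 equiv |  | 4.0 min |

| run | time / min | product / % | solid substrate / % |
|---|---|---|---|
| south | 0.200 | 0.6 | 81.6 |
| south | 0.667 | 3.2 | 44.2 |
| south | 1.00 | 7.2 | 18.7 |
| south | 1.50 | 15.8 | 0 |
| south | 2.50 | 27.8 | 0.4 |
| south | 3.00 | 32.2 | 0.4 |
| south | 4.00 | 36.5 | 0 |
| north-west | 0.333 | 1.5 | 94.1 |
| north-west | 0.500 | 3.0 | 91.0 |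
| north-west | 0.667 | 4.8 | 87.6 |
| north-west | 1.00 | 8.4 | 81.7 |
| north-west | 1.50 | 14.9 | 72.9 |
| north-west | 2.50 | 28.6 | 55.1 |
| north-west | 4.00 | 48.3 | 29.2 |

(scatter of a reading: 0.3 percentage points)

- solid substrate is a solid; its amount is given per volume of the solution
- at the start none of the solid substrate is in solution
- what has only dissolved of solid substrate counts as not reacted
- where the amount of solid substrate changes, what is given in equivalents or mol% on it follows

- the flask that ends with the higher amount of product, in percent of the solid substrate charged, or "neither" when 2 percentage points or less lies between them (autumn / dusk / neither)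
- final product, as a percentage of the solid substrate charged, in autumn
- final product, as a percentage of the solid substrate charged, in dusk

1. In the north-west run, the solid substrate fell almost in a straight line, from 94.1% to 29.2%. With 69 mM charged, that made a steady feed into solution, the mM of solid going per minute however much lay there (zero-order), of 12.2 mM min⁻¹.

2. I divided each charge c(solid substrate) by the feed to get how long the solid lasts: 6.55 min in autumn and 1.64 min in dusk. So autumn should still be feeding at 6.0 min, but dusk should lose its solid before 4.0 min.

3. Over its last two readings, north-west product rose by 9.06 mM min⁻¹, and that line met zero at 0.322 min. Carried to autumn, the line gave 64.3%.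

4. Dusk has the same equivalents as south and north-west, and its loading lies between theirs. So I put dusk between their readings at 4.0 min, 36.5% and 48.3%. That put my autumn estimate 16 percentage points above the top of that bracket, and I committed to autumn.

5. The weak link was step 3, which ran a line 2.00 min past its last reading. South showed a line bending: after its solid read 0% at 1.50 min, its product rate sank from 1.56 mM min⁻¹ to 0.559 mM min⁻¹. By step 2, autumn's solid outlasts its run, so I kept the estimate.

The forecast, made from the same runs, said autumn, with 63% for autumn and 47% for dusk, holding that “this is dissolution, not reaction”.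

The flasks gave 66.8% in autumn and 46.8% in dusk, so autumn led.

    starting material + partner → intermediate (k = 7.80 L mol⁻¹ s⁻¹)
    second reagent + intermediate ⇌ product (K = 15.0 L mol⁻¹, k = 0.110 L mol⁻¹ s⁻¹)
    solid substrate ⇌ starting material, rate k3*(cs3 - [starting material]) while solid is left; crystals form when [starting material] > cs3 (solubility = 9.40 mM, k = 0.0230 s⁻¹)

Autumn ended 2.5 points above my line, and dusk fell inside my bracket. The feed put the solid left in autumn at 8.41%, and the flask held 8.89%. A further flask was autumn with 1.00 equiv of second reagent. Its solid charge was unchanged, so the same feed again gave 8.41%, and it held 8.89%. The feed counts what enters solution, not what becomes product: that flask reached 33.4% product, with 56.0% standing as intermediate.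

All runs are simulated with made-up constants, noise included.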